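**Strategy.** The bromocyclohexane ring is disconnected at the bond between its CHBr carbon (C6) and the adjacent quaternary, methyl-bearing carbon (C7). C6 is carried as an aldehyde and C7 as the β-carbon of a temporary δ-lactone that ties the C3 oxygen (C3 later becomes the exocyclic methylene carbon) to C9. Hydrogen-atom-transfer photocatalysis turns the aldehyde into an acyl radical that closes the six-membered ring onto C7, giving a bridged keto-lactone and fixing the quaternary centre relative to C2. The step exploits the 1,4-relationship of C6 and C9 across C7 and the cis-1,3 placement of C3 and the C8 branch on the cyclohexane ring. The C6 ketone then becomes the equatorial bromide.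

Key step: step 11

Numbering used below: C1 benzylic CH2; C2 ring CH carrying it; C3 ring carbon of the exocyclic methylene; C4, C5 ring CH2; C6 ring CHBr; C7 quaternary ring carbon (CH3); C8, C9 chain CH2; C10 chain CHBr; C11 C(OH)CH3; C12, C13 CH2; C14 ester CH–O; C15 isopropenyl carbon. Ar = 5-(tert-butoxycarbonyl)-2-[(triisopropylsilyl)oxy]phenyl. Assumption: the enantiomer of the fructose-derived Shi ketone (made from L-sorbose) is available as a catalyst.

Step 1
Reactants: 1 (R)-4-benzyloxazolidin-2-one; 2 acryloyl chloride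
Product: 4 (R)-3-acryloyl-4-benzyloxazolidin-2-one, via N-lithio oxazolidinone 3 (not isolated)
Conditions: n-BuLi, THF, −78 °C; then 2, −78 to 0 °C
Reagents that add atoms: none
Why: N-acylation of the lithiated Evans auxiliary by the acid chloride is fast at low temperature and leaves the auxiliary stereocentre untouched.

Step 2
Reactants: 5 tert-butyl 4-hydroxybenzoate
Product: 6 tert-butyl 4-hydroxy-3-iodobenzoate
Conditions: N-iodosuccinimide, TsOH·H2O (10 mol %), MeCN, rt
Reagents that add atoms: N-iodosuccinimide O=C1CCC(=O)N1I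
Why: Electrophilic aromatic iodination goes ortho to the phenol because the para position is blocked by the ester.

Step 3
Reactants: 6 tert-butyl 4-hydroxy-3-iodobenzoate
Product: 7 tert-butyl 3-iodo-4-[(triisopropylsilyl)oxy]benzoate
Conditions: TIPSOTf, 2,6-lutidine, CH2Cl2, 0 °C
Reagents that add atoms: triisopropylsilyl trifluoromethanesulfonate CC(C)[Si](OS(=O)(=O)C(F)(F)F)(C(C)C)C(C)C
Why: Silylation of the hindered phenol with a silyl triflate gives an aryl silyl ether that should survive every step up to the final fluoride treatment.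

Step 4
Reactants: 7 tert-butyl 3-iodo-4-[(triisopropylsilyl)oxy]benzoate; 4 (R)-3-acryloyl-4-benzyloxazolidin-2-one
Product: 8 (R)-4-benzyl-3-[(E)-3-Ar-prop-2-enoyl]oxazolidin-2-one
Conditions: Pd(OAc)2 (5 mol %), P(o-tol)3, Et3N, MeCN, 80 °C
Reagents that add atoms: none
Why: Mizoroki–Heck coupling of the aryl iodide with the electron-poor acrylimide should give the E-cinnamoyl imide.

Step 5
Reactants: 8 (R)-4-benzyl-3-[(E)-3-Ar-prop-2-enoyl]oxazolidin-2-one
Product: 9 (R)-4-benzyl-3-(3-Ar-propanoyl)oxazolidin-2-one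
Conditions: H2 (1 atm), Pd/C, EtOAc, rt
Reagents that add atoms: none
Why: Heterogeneous hydrogenation saturates only the conjugated C=C bond and leaves the arene, silyl ether and esters intact.

Step 6
Reactants: 9 (R)-4-benzyl-3-(3-Ar-propanoyl)oxazolidin-2-one; 10 pent-4-enal
Product: 12 (R)-4-benzyl-3-[(2R,3S)-2-(ArCH2)-3-hydroxyhept-6-enoyl]oxazolidin-2-one, via dibutylboron Z-enolate 11 (not isolated)
Conditions: Bu2BOTf, Et3N, CH2Cl2, −78 to 0 °C; then 10, −78 to 0 °C; then pH 7 buffer, MeOH, H2O2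
Reagents that add atoms: none
Why: Evans syn-aldol reaction: the Z-boron enolate reacts through a Zimmerman–Traxler chair in which the benzyl group of the (R)-auxiliary blocks one enolate face, which sets C2 (R) and the temporary C3 carbinol (S) syn to each other.

Step 7
Reactants: 12 (R)-4-benzyl-3-[(2R,3S)-2-(ArCH2)-3-hydroxyhept-6-enoyl]oxazolidin-2-one
Product: 13 (2R,3S)-2-(ArCH2)-3-hydroxy-N-methoxy-N-methylhept-6-enamide
Conditions: MeNH(OMe)·HCl, AlMe3, CH2Cl2, −20 to 0 °C
Reagents that add atoms: N,O-dimethylhydroxylamine hydrochloride CNOC.Cl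
Why: Weinreb transamidation with the aluminium amide is assisted by the free β-hydroxyl, releases the auxiliary and should not epimerise C2.

Step 8
Reactants: 13 (2R,3S)-2-(ArCH2)-3-hydroxy-N-methoxy-N-methylhept-6-enamide
Product: 14 (3R,4S)-3-(ArCH2)-4-hydroxyoct-7-en-2-one
Conditions: MeMgBr (3 equiv), THF, −20 to 0 °C
Reagents that add atoms: methylmagnesium bromide C[Mg]Br
Why: Grignard addition to the Weinreb amide stops at the ketone through the chelated tetrahedral intermediate, while the hindered tert-butyl benzoate should not react at this temperature.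

Step 9
Reactants: 14 (3R,4S)-3-(ArCH2)-4-hydroxyoct-7-en-2-one
Product: 16 (5S,6S)-5-(ArCH2)-6-(but-3-en-1-yl)-4-methyl-5,6-dihydro-2H-pyran-2-one, via ester-stabilised phosphorus ylide 15 (not isolated)
Conditions: Ph3P=C=C=O, toluene, 110 °C
Reagents that add atoms: (triphenylphosphoranylidene)ketene O=C=C=P(c1ccccc1)(c1ccccc1)c1ccccc1
Why: Bestmann-ylide lactonisation: the hydroxyl adds to the ketene ylide and the resulting ester ylide undergoes an intramolecular Wittig reaction with the methyl ketone under neutral conditions, so the ring fixes the Z-geometry of C7=C8 and the syn aldol becomes the cis-5,6-lactone without epimerisation at C2.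

Step 10
Reactants: 16 (5S,6S)-5-(ArCH2)-6-(but-3-en-1-yl)-4-methyl-5,6-dihydro-2H-pyran-2-one
Product: 18 (5S,6S)-5-(ArCH2)-4-methyl-6-(3-oxopropyl)-5,6-dihydro-2H-pyran-2-one, via vicinal diol 17 (not isolated)
Conditions: OsO4 (2 mol %), NaIO4, 2,6-lutidine, dioxane–H2O, rt
Reagents that add atoms: sodium periodate [Na+].[O-]I(=O)(=O)=O
Why: Lemieux–Johnson cleavage: OsO4 dihydroxylates only the electron-rich terminal alkene (the conjugated lactone alkene is inert) and periodate cleaves the diol to the C6 aldehyde.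

Step 11
Reactants: 18 (5S,6S)-5-(ArCH2)-4-methyl-6-(3-oxopropyl)-5,6-dihydro-2H-pyran-2-one
Product: 19 (1S,5S,9S)-9-(ArCH2)-5-methyl-2-oxabicyclo[3.3.1]nonane-3,6-dione
Conditions: (n-Bu4N)4W10O32 (2 mol %), MeCN (0.01 M), 390 nm LEDs, argon, rt
Reagents that add atoms: none
Why: The excited decatungstate anion abstracts the aldehydic hydrogen of 18 to give a nucleophilic acyl radical at C6, which adds to the β-carbon C7 of the unsaturated lactone, and back hydrogen transfer from the reduced photocatalyst to the resulting C8 radical closes a redox-neutral cycle. The closest known reaction type is the decatungstate-photocatalysed hydroacylation of electron-poor alkenes (Giese-type acyl radical addition), here run intramolecularly. The cyclohexane ring C2–C3–C4–C5–C6–C7 closes in a chair-like 6-exo-trig mode with the C3 side chain axial on the half-chair lactone, so the product is a 2-oxabicyclo[3.3.1]nonane. The new quaternary stereocentre C7 is controlled by the C3 stereocentre, because the three-atom tether can reach C7 only from the lactone face that carries the C3 chain; this places the C8 branch cis to the C3 oxygen and, since 18 is the cis-5,6-lactone, trans to the arylmethyl group on C2. The step needs hydrogen abstraction at the aldehyde rather than at benzylic or silyl-isopropyl C–H bonds and attack at the β- rather than the α-carbon; the weak, hydridic aldehyde C–H bond secures the first, and the polarised acceptor together with six- versus seven-membered ring closure secures the second. Decarbonylation of the primary acyl radical is slow at room temperature.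

Step 12
Reactants: 19 (1S,5S,9S)-9-(ArCH2)-5-methyl-2-oxabicyclo[3.3.1]nonane-3,6-dione
Product: 20 (1S,5S,9S)-6-bromo-9-(ArCH2)-5-methyl-2-oxabicyclo[3.3.1]non-6-en-3-one
Conditions: P(OPh)3, Br2, CH2Cl2, −60 °C; then 19, Et3N, −60 °C to reflux
Reagents that add atoms: bromine BrBr
Why: The triphenyl phosphite–bromine reagent converts the enolisable ketone into the vinyl bromide by O-phosphonium activation and elimination, and only C5 can lose a proton because C7 is quaternary.

Step 13
Reactants: 20 (1S,5S,9S)-6-bromo-9-(ArCH2)-5-methyl-2-oxabicyclo[3.3.1]non-6-en-3-one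
Product: 21 (1S,5S,6S)-6-(ArCH2)-4-bromo-5-(2-hydroxyethyl)-5-methylcyclohex-3-en-1-ol
Conditions: LiBH4, THF, 0 °C to rt
Reagents that add atoms: none
Why: Hydride reduction opens the lactone to the C3/C9 diol, while the tert-butyl ester and the vinyl bromide should be inert to LiBH4.

Step 14
Reactants: 21 (1S,5S,6S)-6-(ArCH2)-4-bromo-5-(2-hydroxyethyl)-5-methylcyclohex-3-en-1-ol
Product: 22 (1S,2S,3S,4S)-2-(ArCH2)-4-bromo-3-(2-hydroxyethyl)-3-methylcyclohexan-1-ol
Conditions: Mn(dpm)3 (10 mol %), PhSiH3, t-BuOOH, i-PrOH, rt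
Reagents that add atoms: none
Why: Metal-hydride hydrogen-atom-transfer hydrogenation, a reaction type that reduces haloalkenes without loss of halogen: hydrogen adds first to C5 to give the tertiary α-bromo radical at C6, and the second hydrogen is delivered axially, anti to the axial C7 methyl of the chair that holds the C2, C3 and C8 substituents equatorial, which places bromine equatorial (C6 S, cis to the methyl and trans to the C8 branch).

Step 15
Reactants: 22 (1S,2S,3S,4S)-2-(ArCH2)-4-bromo-3-(2-hydroxyethyl)-3-methylcyclohexan-1-ol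
Product: 23 (1S,2S,3S,4S)-2-(ArCH2)-4-bromo-3-(2-iodoethyl)-3-methylcyclohexan-1-ol
Conditions: I2, PPh3, imidazole, CH2Cl2, 0 °C
Reagents that add atoms: iodine II
Why: Appel-type iodination is selective for the unhindered primary C9 alcohol over the flanked secondary C3 alcohol.

Step 16
Reactants: 23 (1S,2S,3S,4S)-2-(ArCH2)-4-bromo-3-(2-iodoethyl)-3-methylcyclohexan-1-ol
Product: 24 (2S,3S,4S)-2-(ArCH2)-4-bromo-3-(2-iodoethyl)-3-methylcyclohexan-1-one
Conditions: Dess–Martin periodinane, CH2Cl2, rt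
Reagents that add atoms: none
Why: Dess–Martin oxidation of the secondary alcohol is neutral, so the C2 centre next to the new C3 ketone and both alkyl halides should survive.

Step 17
Reactants: 25 methyl pent-4-ynoate
Product: 26 N-methoxy-N-methylpent-4-ynamide
Conditions: MeNH(OMe)·HCl, i-PrMgCl, THF, −20 °C
Reagents that add atoms: N,O-dimethylhydroxylamine hydrochloride CNOC.Cl
Why: The magnesium amide formed in the flask converts the methyl ester directly into the Weinreb amide.

Step 18
Reactants: 26 N-methoxy-N-methylpent-4-ynamide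
Product: 27 2-methylhept-1-en-6-yn-3-one
Conditions: isopropenylmagnesium bromide (2.2 equiv), THF, 0 °C
Reagents that add atoms: isopropenylmagnesium bromide C=C(C)[Mg]Br
Why: Grignard addition to the Weinreb amide stops at the enone through the chelated tetrahedral intermediate.

Step 19
Reactants: 27 2-methylhept-1-en-6-yn-3-one
Product: 28 (S)-2-methylhept-1-en-6-yn-3-ol
Conditions: (R)-2-methyl-CBS-oxazaborolidine (10 mol %), BH3·SMe2, THF, −30 °C
Reagents that add atoms: none
Why: Corey–Bakshi–Shibata reduction, in which the isopropenyl group acts as the large substituent, so the (R)-catalyst should deliver hydride to give the (S)-allylic alcohol (C14).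

Step 20
Reactants: 28 (S)-2-methylhept-1-en-6-yn-3-ol
Product: 30 (3S,6E)-7-iodo-2,6-dimethylhepta-1,6-dien-3-ol, via alkenylalane 29 (not isolated)
Conditions: AlMe3 (3 equiv), Cp2ZrCl2 (25 mol %), CH2Cl2, 0 °C to rt; then I2, THF, −30 °C
Reagents that add atoms: trimethylaluminium C[Al](C)C; iodine II
Why: Zirconium-catalysed carboalumination (Negishi) adds methyl and aluminium syn across the terminal alkyne and iodinolysis proceeds with retention, which gives the E-trisubstituted vinyl iodide (C10=C11).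

Step 21
Reactants: 30 (3S,6E)-7-iodo-2,6-dimethylhepta-1,6-dien-3-ol
Product: 31 triethyl{[(3S,6E)-7-iodo-2,6-dimethylhepta-1,6-dien-3-yl]oxy}silane
Conditions: TESCl, imidazole, CH2Cl2, 0 °C
Reagents that add atoms: chlorotriethylsilane CC[Si](Cl)(CC)CC
Why: Silylation masks the C14 hydroxyl so that it does not quench the organozinc reagent of the next step.

Step 22
Reactants: 24 (2S,3S,4S)-2-(ArCH2)-4-bromo-3-(2-iodoethyl)-3-methylcyclohexan-1-one; 31 triethyl{[(3S,6E)-7-iodo-2,6-dimethylhepta-1,6-dien-3-yl]oxy}silane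
Product: 33 (2S,3S,4S)-2-(ArCH2)-4-bromo-3-methyl-3-[(3E,7S)-4,8-dimethyl-7-(triethylsilyloxy)nona-3,8-dien-1-yl]cyclohexan-1-one, via alkylzinc iodide 32 (not isolated)
Conditions: Zn dust (activated with TMSCl and 1,2-dibromoethane), DMA, 40 °C; then 31, Pd(PPh3)4 (5 mol %), THF, rt
Reagents that add atoms: none
Why: Negishi sp3–sp2 coupling: zinc inserts only into the primary C–I bond (the ketone and the neopentyl-type secondary bromide are inert) and the palladium-catalysed coupling forms C9–C10 with retention of the E-geometry.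

Step 23
Reactants: 33 (2S,3S,4S)-2-(ArCH2)-4-bromo-3-methyl-3-[(3E,7S)-4,8-dimethyl-7-(triethylsilyloxy)nona-3,8-dien-1-yl]cyclohexan-1-one
Product: 34 C3-methylidene analogue of 33 (2R,6S,7S in the numbering above)
Conditions: Cp2TiMe2, toluene, 65 °C
Reagents that add atoms: dimethyltitanocene Cp2TiMe2 C[Ti](C)(C1C=CC=C1)C1C=CC=C1
Why: Petasis methylenation is non-basic, so the ketone is converted into the exocyclic methylene without epimerising C2 and faster than the hindered tert-butyl ester can react.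

Step 24
Reactants: 34 C3-methylidene analogue of 33
Product: 36 seco acid (free benzoic acid and free C14 hydroxyl; phenol still as the triisopropylsilyl ether), via trimethylsilyl ester 35 (not isolated)
Conditions: TMSOTf, 2,6-lutidine, CH2Cl2, 0 °C; then AcOH–THF–H2O (3:1:1), rt
Reagents that add atoms: none
Why: The silyl triflate cleaves the tert-butyl ester through the silyl ester with loss of isobutene in a buffered, non-protic medium that should spare the alkenes, and aqueous acetic acid then hydrolyses the silyl ester and the triethylsilyl ether while the aryl silyl ether stays.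

Step 25
Reactants: 36 seco acid
Product: 38 macrolactone (15-membered benzoate of the C14 hydroxyl; C10=C11 E-alkene; phenol as the triisopropylsilyl ether), via mixed anhydride 37 (not isolated)
Conditions: 2,4,6-trichlorobenzoyl chloride, Et3N, THF, rt; then slow addition to DMAP, toluene, 80 °C (1 mM)
Reagents that add atoms: none
Why: Yamaguchi macrolactonisation acylates the C14 hydroxyl through the mixed anhydride under high dilution, and C14 keeps its configuration because only the acyl C–O bond is formed.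

Step 26
Reactants: 38 macrolactone
Product: 39 (10S,11S)-10,11-epoxide of 38
Conditions: ent-Shi ketone (30 mol %), Oxone, K2CO3, Bu4NHSO4, MeCN–dimethoxymethane–aqueous Na2B4O7 buffer, 0 °C
Reagents that add atoms: potassium peroxymonosulfate [K+].[O-]S(=O)(=O)OO
Why: Shi epoxidation: the chiral dioxirane reacts fastest with the trisubstituted E-alkene (the two 1,1-disubstituted alkenes are poor substrates) and its spiro transition state should set the (10S,11S) epoxide under catalyst control.

Step 27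
Reactants: 39 (10S,11S)-10,11-epoxide
Product: 40 O-triisopropylsilyl bromophycolide E [(10R,11S)-bromohydrin]
Conditions: Li2NiBr4, THF, 0 °C to rt
Reagents that add atoms: dilithium tetrabromonickelate Li2NiBr4 [Li+].[Li+].[Ni+2].[Br-].[Br-].[Br-].[Br-]
Why: SN2 opening of the epoxide by soft bromide under near-neutral conditions should occur at the less substituted C10 with inversion (10S to 10R), leaving the tertiary C11 alcohol with retained configuration.

Step 28
Reactants: 40 O-triisopropylsilyl bromophycolide E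
Product: 41 bromophycolide E
Conditions: Bu4NF, AcOH, THF, 0 °C
Reagents that add atoms: none
Why: Fluoride cleaves the aryl silyl ether, and the acetic acid buffer should prevent base-induced closure of the bromohydrin to the epoxide.

**Compound list**

1 | (R)-4-benzyloxazolidin-2-one | O=C1N[C@H](Cc2ccccc2)CO1 | starting material
2 | acryloyl chloride | C=CC(=O)Cl | starting material
3 | N-lithio-(R)-4-benzyloxazolidin-2-one | O=C1N([Li])[C@H](Cc2ccccc2)CO1 | intermediate
4 | (R)-3-acryloyl-4-benzyloxazolidin-2-one | C=CC(=O)N1[C@H](Cc2ccccc2)COC1=O | intermediate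
5 | tert-butyl 4-hydroxybenzoate | CC(C)(C)OC(=O)c1ccc(O)cc1 | starting material
6 | tert-butyl 4-hydroxy-3-iodobenzoate | CC(C)(C)OC(=O)c1ccc(O)c(I)c1 | intermediate
7 | tert-butyl 3-iodo-4-[(triisopropylsilyl)oxy]benzoate | CC(C)(C)OC(=O)c1ccc(O[Si](C(C)C)(C(C)C)C(C)C)c(I)c1 | intermediate
8 | (R)-4-benzyl-3-[(E)-3-Ar-prop-2-enoyl]oxazolidin-2-one | CC(C)(C)OC(=O)c1ccc(O[Si](C(C)C)(C(C)C)C(C)C)c(/C=C/C(=O)N2[C@H](Cc3ccccc3)COC2=O)c1 | intermediate
9 | (R)-4-benzyl-3-(3-Ar-propanoyl)oxazolidin-2-one | CC(C)(C)OC(=O)c1ccc(O[Si](C(C)C)(C(C)C)C(C)C)c(CCC(=O)N2[C@H](Cc3ccccc3)COC2=O)c1 | intermediate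
10 | pent-4-enal | C=CCCC=O | starting material
11 | dibutylboron Z-enolate of 9 | CCCCB(CCCC)O/C(N1[C@H](Cc2ccccc2)COC1=O)=C\Cc1cc(ccc1O[Si](C(C)C)(C(C)C)C(C)C)C(=O)OC(C)(C)C | intermediate
12 | (R)-4-benzyl-3-[(2R,3S)-2-(ArCH2)-3-hydroxyhept-6-enoyl]oxazolidin-2-one | O=C(N1[C@H](Cc2ccccc2)COC1=O)[C@H](Cc1cc(ccc1O[Si](C(C)C)(C(C)C)C(C)C)C(=O)OC(C)(C)C)[C@H](CCC=C)O | intermediate
13 | (2R,3S)-2-(ArCH2)-3-hydroxy-N-methoxy-N-methylhept-6-enamide | CON(C)C(=O)[C@H](Cc1cc(ccc1O[Si](C(C)C)(C(C)C)C(C)C)C(=O)OC(C)(C)C)[C@H](CCC=C)O | intermediate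
14 | (3R,4S)-3-(ArCH2)-4-hydroxyoct-7-en-2-one | CC(=O)[C@H](Cc1cc(ccc1O[Si](C(C)C)(C(C)C)C(C)C)C(=O)OC(C)(C)C)[C@H](CCC=C)O | intermediate
15 | (triphenylphosphoranylidene)acetate ester of 14 | CC(=O)[C@H](Cc1cc(ccc1O[Si](C(C)C)(C(C)C)C(C)C)C(=O)OC(C)(C)C)[C@H](CCC=C)OC(=O)C=P(c1ccccc1)(c1ccccc1)c1ccccc1 | intermediate
16 | (5S,6S)-5-(ArCH2)-6-(but-3-en-1-yl)-4-methyl-5,6-dihydro-2H-pyran-2-one (cis) | O=C1C=C(C)[C@H](Cc2cc(ccc2O[Si](C(C)C)(C(C)C)C(C)C)C(=O)OC(C)(C)C)[C@H](CCC=C)O1 | intermediate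
17 | (5S,6S)-5-(ArCH2)-6-(3,4-dihydroxybutyl)-4-methyl-5,6-dihydro-2H-pyran-2-one (both epimers at the new carbinol) | O=C1C=C(C)[C@H](Cc2cc(ccc2O[Si](C(C)C)(C(C)C)C(C)C)C(=O)OC(C)(C)C)[C@H](CCC(O)CO)O1 | intermediate
18 | (5S,6S)-5-(ArCH2)-4-methyl-6-(3-oxopropyl)-5,6-dihydro-2H-pyran-2-one | O=C1C=C(C)[C@H](Cc2cc(ccc2O[Si](C(C)C)(C(C)C)C(C)C)C(=O)OC(C)(C)C)[C@H](CCC=O)O1 | intermediate
19 | (1S,5S,9S)-9-(ArCH2)-5-methyl-2-oxabicyclo[3.3.1]nonane-3,6-dione | O=C1C[C@@]2(C)[C@H](Cc3cc(ccc3O[Si](C(C)C)(C(C)C)C(C)C)C(=O)OC(C)(C)C)[C@@H](O1)CCC2=O | intermediate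
20 | (1S,5S,9S)-6-bromo-9-(ArCH2)-5-methyl-2-oxabicyclo[3.3.1]non-6-en-3-one | O=C1C[C@@]2(C)[C@H](Cc3cc(ccc3O[Si](C(C)C)(C(C)C)C(C)C)C(=O)OC(C)(C)C)[C@@H](O1)CC=C2Br | intermediate
21 | (1S,5S,6S)-6-(ArCH2)-4-bromo-5-(2-hydroxyethyl)-5-methylcyclohex-3-en-1-ol | OCC[C@@]1(C)[C@H](Cc2cc(ccc2O[Si](C(C)C)(C(C)C)C(C)C)C(=O)OC(C)(C)C)[C@@H](O)CC=C1Br | intermediate
22 | (1S,2S,3S,4S)-2-(ArCH2)-4-bromo-3-(2-hydroxyethyl)-3-methylcyclohexan-1-ol | OCC[C@@]1(C)[C@H](Cc2cc(ccc2O[Si](C(C)C)(C(C)C)C(C)C)C(=O)OC(C)(C)C)[C@@H](O)CC[C@@H]1Br | intermediate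
23 | (1S,2S,3S,4S)-2-(ArCH2)-4-bromo-3-(2-iodoethyl)-3-methylcyclohexan-1-ol | ICC[C@@]1(C)[C@H](Cc2cc(ccc2O[Si](C(C)C)(C(C)C)C(C)C)C(=O)OC(C)(C)C)[C@@H](O)CC[C@@H]1Br | intermediate
24 | (2S,3S,4S)-2-(ArCH2)-4-bromo-3-(2-iodoethyl)-3-methylcyclohexan-1-one | ICC[C@@]1(C)[C@H](Cc2cc(ccc2O[Si](C(C)C)(C(C)C)C(C)C)C(=O)OC(C)(C)C)C(=O)CC[C@@H]1Br | intermediate
25 | methyl pent-4-ynoate | C#CCCC(=O)OC | starting material
26 | N-methoxy-N-methylpent-4-ynamide | C#CCCC(=O)N(C)OC | intermediate
27 | 2-methylhept-1-en-6-yn-3-one | C#CCCC(=O)C(C)=C | intermediate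
28 | (S)-2-methylhept-1-en-6-yn-3-ol | C=C(C)[C@@H](O)CCC#C | intermediate
29 | (E)-alkenyl(dimethyl)alane of 28, as its dimethylaluminium alkoxide | C=C(C)[C@@H](O[Al](C)C)CC/C(C)=C/[Al](C)C | intermediate
30 | (3S,6E)-7-iodo-2,6-dimethylhepta-1,6-dien-3-ol | C=C(C)[C@@H](O)CC/C(C)=C/I | intermediate
31 | triethyl{[(3S,6E)-7-iodo-2,6-dimethylhepta-1,6-dien-3-yl]oxy}silane | C=C(C)[C@@H](O[Si](CC)(CC)CC)CC/C(C)=C/I | intermediate
32 | alkylzinc iodide from 24 (C9–ZnI) | I[Zn]CC[C@@]1(C)[C@H](Cc2cc(ccc2O[Si](C(C)C)(C(C)C)C(C)C)C(=O)OC(C)(C)C)C(=O)CC[C@@H]1Br | intermediate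
33 | (2S,3S,4S)-2-(ArCH2)-4-bromo-3-methyl-3-[(3E,7S)-4,8-dimethyl-7-(triethylsilyloxy)nona-3,8-dien-1-yl]cyclohexan-1-one | C=C(C)[C@@H](O[Si](CC)(CC)CC)CC/C(C)=C/CC[C@@]1(C)[C@H](Cc2cc(ccc2O[Si](C(C)C)(C(C)C)C(C)C)C(=O)OC(C)(C)C)C(=O)CC[C@@H]1Br | intermediate
34 | C3-methylidene analogue of 33 (2R,6S,7S,14S; tert-butyl ester, C14 triethylsilyl ether, aryl triisopropylsilyl ether) | C=C(C)[C@@H](O[Si](CC)(CC)CC)CC/C(C)=C/CC[C@@]1(C)[C@H](Cc2cc(ccc2O[Si](C(C)C)(C(C)C)C(C)C)C(=O)OC(C)(C)C)C(=C)CC[C@@H]1Br | intermediate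
35 | trimethylsilyl ester of 36 with C14 still as the triethylsilyl ether | C=C(C)[C@@H](O[Si](CC)(CC)CC)CC/C(C)=C/CC[C@@]1(C)[C@H](Cc2cc(ccc2O[Si](C(C)C)(C(C)C)C(C)C)C(=O)O[Si](C)(C)C)C(=C)CC[C@@H]1Br | intermediate
36 | seco acid (free benzoic acid, free C14 hydroxyl, aryl triisopropylsilyl ether) | C=C(C)[C@@H](O)CC/C(C)=C/CC[C@@]1(C)[C@H](Cc2cc(ccc2O[Si](C(C)C)(C(C)C)C(C)C)C(=O)O)C(=C)CC[C@@H]1Br | intermediate
37 | mixed anhydride of 36 with 2,4,6-trichlorobenzoic acid | C=C(C)[C@@H](O)CC/C(C)=C/CC[C@@]1(C)[C@H](Cc2cc(ccc2O[Si](C(C)C)(C(C)C)C(C)C)C(=O)OC(=O)c2c(Cl)cc(Cl)cc2Cl)C(=C)CC[C@@H]1Br | intermediate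
38 | macrolactone with C10=C11 E-alkene (O-triisopropylsilyl) | C=C(C)[C@@H]1CC/C(C)=C/CC[C@@]2(C)[C@H](Cc3cc(ccc3O[Si](C(C)C)(C(C)C)C(C)C)C(=O)O1)C(=C)CC[C@@H]2Br | intermediate
39 | (10S,11S)-10,11-epoxide of 38 | C=C(C)[C@@H]1CC[C@]3(C)O[C@H]3CC[C@@]2(C)[C@H](Cc4cc(ccc4O[Si](C(C)C)(C(C)C)C(C)C)C(=O)O1)C(=C)CC[C@@H]2Br | intermediate
40 | O-triisopropylsilyl bromophycolide E | C=C(C)[C@@H]1CC[C@](C)(O)[C@H](Br)CC[C@@]2(C)[C@H](Cc3cc(ccc3O[Si](C(C)C)(C(C)C)C(C)C)C(=O)O1)C(=C)CC[C@@H]2Br | intermediate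
41 | bromophycolide E | C=C(C)[C@@H]1CC[C@](C)(O)[C@H](Br)CC[C@@]2(C)[C@H](Cc3cc(ccc3O)C(=O)O1)C(=C)CC[C@@H]2Br | target

**Step count.** Total: 28 steps. Longest linear sequence: 22 steps (from 5: steps 2–16 and 22–28).

**Steps most likely to fail**

Step 11 (acyl-radical ring closure). What may go wrong: hydrogen abstraction by the photocatalyst at the benzylic or silyl-isopropyl C–H bonds instead of the aldehyde, or addition to the hindered β,β-disubstituted acceptor that is too slow to outrun decarbonylation and simple reduction of the acyl radical. Fallback (group-transfer radical chain in place of photocatalytic hydrogen abstraction): setting out from aldehyde 18, Pinnick oxidation (NaClO2, NaH2PO4, 2-methylbut-2-ene, t-BuOH–H2O) should give the lactone carboxylic acid F1; (PhSe)2 and PBu3 in CH2Cl2 should convert it into the Se-phenyl selenoester F2; (Me3Si)3SiH and AIBN in dilute benzene at 80 °C should release the same C6 acyl radical by selenium abstraction and lead back to 19.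

Step 14 (hydrogen-atom-transfer hydrogenation of the vinyl bromide). What may go wrong: loss of bromine from the α-bromo radical or its metal-bound form, and insufficient facial selectivity in the second hydrogen delivery. Fallback (tin hydride monoreduction of a geminal dibromide in place of alkene hydrogenation): setting out from ketone 19, 1,2-bis(tert-butyldimethylsilyl)hydrazine with catalytic Sc(OTf)3 should give the N-silyl hydrazone F3; CuBr2 and Et3N in MeOH should convert it into the geminal dibromide F4; LiBH4 should open the lactone to the dibromo diol F5; Bu3SnH (1.0 equiv) with Et3B and air at −78 °C should remove one bromine, the α-bromo radical taking hydrogen axially as argued for step 14, which returns to 22 (steps 12–14 are then not run).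

Step 27 (bromide opening of the epoxide). What may go wrong: attack of bromide at the tertiary C11 or Lewis-acid-induced rearrangement of the epoxide to a ketone, that is, loss of regiocontrol. Fallback (bromonium ion and water in place of epoxide and bromide): setting out from alkene 38, N-bromosuccinimide in THF–H2O at 0 °C should add bromine at C10 and water at the more substituted C11 in an anti sense across the E-alkene, giving 40 together with its (10S,11R)-diastereomer F6, which is removed by chromatography; the route is rejoined at 40 and step 26 is not run. The price is loss of facial control.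

Further compounds
F1 | step 11 | 3-[(2S,3S)-3-(ArCH2)-4-methyl-6-oxo-3,6-dihydro-2H-pyran-2-yl]propanoic acid | O=C1C=C(C)[C@H](Cc2cc(ccc2O[Si](C(C)C)(C(C)C)C(C)C)C(=O)OC(C)(C)C)[C@H](CCC(=O)O)O1
F2 | step 11 | Se-phenyl selenoester of F1 | O=C1C=C(C)[C@H](Cc2cc(ccc2O[Si](C(C)C)(C(C)C)C(C)C)C(=O)OC(C)(C)C)[C@H](CCC(=O)[Se]c2ccccc2)O1
F3 | step 14 | N-(tert-butyldimethylsilyl)hydrazone of 19 at C6 | O=C1C[C@@]2(C)[C@H](Cc3cc(ccc3O[Si](C(C)C)(C(C)C)C(C)C)C(=O)OC(C)(C)C)[C@@H](O1)CCC2=NN[Si](C)(C)C(C)(C)C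
F4 | step 14 | (1S,5S,9S)-6,6-dibromo-9-(ArCH2)-5-methyl-2-oxabicyclo[3.3.1]nonan-3-one | O=C1C[C@@]2(C)[C@H](Cc3cc(ccc3O[Si](C(C)C)(C(C)C)C(C)C)C(=O)OC(C)(C)C)[C@@H](O1)CCC2(Br)Br
F5 | step 14 | (1S,2S,3S)-2-(ArCH2)-4,4-dibromo-3-(2-hydroxyethyl)-3-methylcyclohexan-1-ol | OCC[C@@]1(C)[C@H](Cc2cc(ccc2O[Si](C(C)C)(C(C)C)C(C)C)C(=O)OC(C)(C)C)[C@@H](O)CCC1(Br)Br
F6 | step 27 | (10S,11R)-diastereomer of 40 | C=C(C)[C@@H]1CC[C@@](C)(O)[C@@H](Br)CC[C@@]2(C)[C@H](Cc3cc(ccc3O[Si](C(C)C)(C(C)C)C(C)C)C(=O)O1)C(=C)CC[C@@H]2Br
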